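**Plan**

- Retrosynthesis: cut C12–C13 (sp3–sp2 coupling to the butenolide), then C11=C12 (methylenation), then open both rings at C5–C10 and C8–C9 in one [4+2] step, and finally cut the chain at C1–C10 (sp3–sp2 coupling), C7=C8 (aldol condensation) and C3–C4 (conjugate allylation).
- Enabling feature: rings A (C1–C5, C10) and B (C5–C10) are fused through C5–C10, C6 bears oxygen and C9 bears C11. C5=C6(OSi)–C7=C8 can therefore act as a 2-silyloxy diene and C9=C10, acylated at C11, as the dienophile, with C1–C4 as the tether.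
- Forward: the C1–C8 chain is built from mesityl oxide, the (E)-enoyl imide is joined at C1–C10, rings A and B close together, the oxidation pattern at C6/C8/C9/C11 is adjusted, and the C12–C16 butenolide is attached last.
- Stereochemistry: C10 comes from the (S)-4-benzyloxazolidinone (the diene adds opposite the benzyl group of the aluminium chelate). C5 comes from the endo transition state of the (E)-dienophile (trans fusion). C6 comes from α-face hydride delivery to the 6-ketone (6β-OH).

Key step: step 7

Remark: ring atoms are numbered as in labdanes (C1–C10 in the bicycle, C11 on C9, methyl groups on C4, C4, C8 and C10); β is the face of the C10 methyl group; "octal-n-ene" is the octahydronaphthalene with that numbering; TBS is tert-butyldimethylsilyl.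
Assumption: (E)-3-iodobut-2-enoic acid (10) is taken as a purchasable building block; its (E) geometry fixes the dienophile geometry.

Step 1
Reactants: 1 4-methylpent-3-en-2-one (mesityl oxide); 2 allyltrimethylsilane
Product: 3 4,4-dimethylhept-6-en-2-one
Conditions: TiCl4, CH2Cl2, −78 °C; H2O
Reagents that add atoms: none
Why: Hosomi–Sakurai conjugate allylation: TiCl4 activates the enone and the allylsilane adds through its γ-carbon to the β,β-disubstituted carbon, which should build the quaternary C4 with both methyl groups and leave a terminal alkene as the later C1 handle (no stereocentre).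

Step 2
Reactants: 3 4,4-dimethylhept-6-en-2-one; 4 acetaldehyde
Product: 6 2-hydroxy-6,6-dimethylnon-8-en-4-one (racemic), via lithium enolate 5 (not isolated)
Conditions: LiN(i-Pr)2, THF, −78 °C; then 4, −78 °C; H2O
Reagents that add atoms: none
Why: Directed aldol addition: LiN(i-Pr)2 removes a proton from the methyl group (kinetically favoured over the neopentyl CH2) and the enolate adds to acetaldehyde; the new carbinol centre is racemic and disappears in step 3.

Step 3
Reactants: 6 2-hydroxy-6,6-dimethylnon-8-en-4-one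
Product: 8 (E)-6,6-dimethylnona-2,8-dien-4-one, via mesylate 7 (not isolated)
Conditions: MsCl, Et3N, CH2Cl2, 0 °C to rt
Reagents that add atoms: none
Why: Mesylation followed by E1cB elimination (aldol condensation completed) should give the conjugated enone with the thermodynamically favoured (E) geometry at what becomes C7=C8.

Step 4
Reactants: 8 (E)-6,6-dimethylnona-2,8-dien-4-one
Product: 9 tert-butyl{[(2E,4Z)-6,6-dimethylnona-2,4,8-trien-4-yl]oxy}dimethylsilane
Conditions: TBSOTf, Et3N, CH2Cl2, 0 °C
Reagents that add atoms: tert-butyldimethylsilyl trifluoromethanesulfonate, CC(C)(C)[Si](C)(C)OS(=O)(=O)C(F)(F)F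
Why: Soft enolisation: O-silylation to the oxocarbenium ion and deprotonation of the α'-CH2 by Et3N should give the cross-conjugated 2-silyloxy diene, (Z) at the enol ether because the tert-alkyl group avoids A(1,3) strain with the propenyl group, so that C4 sits on the outside of the s-cis diene.

Step 5
Reactants: 10 (E)-3-iodobut-2-enoic acid; 11 (S)-4-benzyloxazolidin-2-one
Product: 13 (S)-4-benzyl-3-[(E)-3-iodobut-2-enoyl]oxazolidin-2-one, via mixed pivalic anhydride 12 (not isolated)
Conditions: t-BuCOCl, Et3N, THF, −20 °C; then 11, LiCl, rt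
Reagents that add atoms: none
Why: N-Acylation of the oxazolidinone through the mixed pivalic anhydride under LiCl/Et3N, without strong base, so that the β-iodo enoyl unit keeps its (E) geometry and is not attacked at the β-carbon.

Step 6
Reactants: 9 tert-butyl{[(2E,4Z)-6,6-dimethylnona-2,4,8-trien-4-yl]oxy}dimethylsilane; 13 (S)-4-benzyl-3-[(E)-3-iodobut-2-enoyl]oxazolidin-2-one
Product: 15 (S)-4-benzyl-3-[(2E,8Z,10E)-9-(tert-butyldimethylsilyloxy)-3,7,7-trimethyldodeca-2,8,10-trienoyl]oxazolidin-2-one, via alkylborane 14 (not isolated)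
Conditions: 9-BBN, THF, 0 °C to rt; then 13, PdCl2(dppf) (5 mol%), AsPh3, K3PO4 (anhydrous), DMF, rt to 40 °C
Reagents that add atoms: none
Why: B-alkyl Suzuki–Miyaura coupling: 9-BBN hydroborates only the monosubstituted alkene (anti-Markovnikov; the hindered, conjugated silyloxy diene reacts far more slowly) and the alkylborane couples with the vinyl iodide with retention, which fixes the (E) geometry of the trisubstituted C9=C10 dienophile, while anhydrous phosphate spares the silyl dienol ether and the imide.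

Step 7
Reactants: 15 (S)-4-benzyl-3-[(2E,8Z,10E)-9-(tert-butyldimethylsilyloxy)-3,7,7-trimethyldodeca-2,8,10-trienoyl]oxazolidin-2-one
Product: 16 (S)-4-benzyl-3-acyloxazolidin-2-one of 6-(tert-butyldimethylsilyloxy)-4,4,8β,10β-tetramethyl-trans-octal-6-ene-9β-carboxylic acid (5α-H, 8α-H, 9α-H)
Conditions: Me2AlCl (1.5–2 equiv), CH2Cl2, −78 to −20 °C; aqueous potassium sodium tartrate
Reagents that add atoms: none
Why: More than one equivalent of Me2AlCl converts the imide into its cationic, two-point aluminium chelate with the enoyl unit held s-cis, and the tethered 2-silyloxy diene adds in a concerted but asynchronous [4+2] process in which the nucleophilic C5 bonds first to the β-carbon C10 and C9 then closes onto C8 (Mukaiyama–Michael character). The closest known reaction type is the Lewis-acid-promoted intramolecular Diels–Alder reaction of trienoyl oxazolidinones with a four-carbon tether, which gives trans-fused octalins. Ring A closes through the tether as a six-membered carbocycle by the C5–C10 bond (6-exo-trig with respect to the C9=C10 acceptor) and ring B is the cyclohexene of the cycloaddition itself (C5–C10 plus C8–C9, the new double bond being the C6=C7 silyl enol ether). C10 is set by the auxiliary, whose benzyl group shields one face of the chelate so that the diene adds to the Cα-si face (10S with the (E)-dienophile); C5 is set by the endo transition state with the chelated carbonyl under the diene, which puts H-5 anti to the C10 methyl (trans fusion); C8 and C9 follow from suprafacial addition to the (E)-propenyl terminus and the (E)-enoyl unit and are removed in steps 9 and 10. The step needs facial selectivity (benzyl group of the rigid chelate), endo selectivity (Lewis-acid complexation, chair-like tether favoured by the C4 gem-dimethyl group) and a geometrically pure (E)-dienophile (from the stereoretentive coupling of step 6); the silyl group is tert-butyldimethylsilyl so that the dienol ether survives the Lewis acid.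

Step 8
Reactants: 16 N-acyl oxazolidinone of the Diels–Alder adduct
Product: 17 S-ethyl 6-(tert-butyldimethylsilyloxy)-4,4,8β,10β-tetramethyl-trans-octal-6-ene-9β-carbothioate (5α-H)
Conditions: EtSH, n-BuLi, THF, 0 °C (LiSEt); then 16, 0 °C; H2O
Reagents that add atoms: ethanethiol (as LiSEt), CCS
Why: Nucleophilic cleavage of the N-acyl oxazolidinone by lithium ethanethiolate: the small, soft thiolate should attack the exocyclic carbonyl although it is flanked by C8 and the quaternary C10, does not touch the silyl enol ether, and gives a thioester whose α-proton and carbonyl are reactive enough for steps 10 and 11.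

Step 9
Reactants: 17 S-ethyl 6-(tert-butyldimethylsilyloxy)-4,4,8β,10β-tetramethyl-trans-octal-6-ene-9β-carbothioate
Product: 18 S-ethyl 4,4,8,10β-tetramethyl-6-oxo-octal-7-ene-9β-carbothioate (5α-H, trans-fused)
Conditions: Pd(OAc)2 (1.1 equiv), MeCN, rt
Reagents that add atoms: none
Why: Saegusa–Ito oxidation: Pd(OAc)2 palladates C7 of the silyl enol ether and syn β-hydride elimination of H-8 (the only β-hydrogen) should give the 7-en-6-one, which removes the C8 stereocentre.

Step 10
Reactants: 18 S-ethyl 4,4,8,10β-tetramethyl-6-oxo-octal-7-ene-9β-carbothioate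
Product: 19 S-ethyl 6-(tert-butyldimethylsilyloxy)-4,4,8,10β-tetramethyl-octala-6,8-diene-9-carbothioate (5α-H)
Conditions: TBSOTf, Et3N, CH2Cl2, 0 °C
Reagents that add atoms: tert-butyldimethylsilyl trifluoromethanesulfonate, CC(C)(C)[Si](C)(C)OS(=O)(=O)C(F)(F)F
Why: Soft enolisation of a vinylogous β-dicarbonyl system: H-9 is α to the thioester and γ to the enone, so O-silylation of the ketone and deprotonation at C9 should give the through-conjugated silyl dienol ether, which moves the ring double bond to C8=C9 and removes the C9 stereocentre.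

Step 11
Reactants: 19 S-ethyl 6-(tert-butyldimethylsilyloxy)-4,4,8,10β-tetramethyl-octala-6,8-diene-9-carbothioate
Product: 20 [6-(tert-butyldimethylsilyloxy)-4,4,8,10β-tetramethyl-octala-6,8-dien-9-yl]methanol (5α-H)
Conditions: i-Bu2AlH (3 equiv), CH2Cl2, −78 to −20 °C; aqueous potassium sodium tartrate
Reagents that add atoms: none
Why: Hydride reduction of the thioester with i-Bu2AlH to the primary allylic alcohol (C11); the silyl dienol ether is inert to hydride and keeps the 8,9-double bond in place.

Step 12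
Reactants: 20 [6-(tert-butyldimethylsilyloxy)-4,4,8,10β-tetramethyl-octala-6,8-dien-9-yl]methanol
Product: 22 9-(hydroxymethyl)-4,4,8,10β-tetramethyl-octal-8-en-6β-ol (5α-H; the 6β,11-diol), via 6-ketone 21 (not isolated)
Conditions: Bu4NF, AcOH, THF, −78 to −20 °C; then NaBH4, MeOH, −20 °C
Reagents that add atoms: none
Why: Fluoride desilylation gives the dienolate, which AcOH protonates kinetically at the α-carbon C7 to the β,γ-unsaturated 6-ketone (the deconjugated pattern known from 5(10)-en-3-one steroids), and NaBH4 then delivers hydride to the α face, away from the axial methyl groups on C4 and C10, which sets the 6β (axial) hydroxyl (C6 R).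

Step 13
Reactants: 22 9-(hydroxymethyl)-4,4,8,10β-tetramethyl-octal-8-en-6β-ol
Product: 23 6β-hydroxy-4,4,8,10β-tetramethyl-octal-8-ene-9-carbaldehyde (5α-H)
Conditions: MnO2, CH2Cl2, rt
Reagents that add atoms: none
Why: Allylic oxidation with MnO2, selective for the primary allylic alcohol over the hindered, non-allylic secondary 6β-hydroxyl.

Step 14
Reactants: 23 6β-hydroxy-4,4,8,10β-tetramethyl-octal-8-ene-9-carbaldehyde
Product: 24 4,4,8,10β-tetramethyl-9-vinyl-octal-8-en-6β-ol (5α-H)
Conditions: Ph3PCH3Br, KN(SiMe3)2, THF, 0 °C; then 23, 0 °C to rt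
Reagents that add atoms: methyltriphenylphosphonium bromide, C[P+](c1ccccc1)(c1ccccc1)c1ccccc1.[Br-]
Why: Wittig methylenation of the hindered enal (as for β-cyclocitral-type aldehydes) should give the 9-vinyl diene; excess ylide covers the free hydroxyl.

Step 15
Reactants: 24 4,4,8,10β-tetramethyl-9-vinyl-octal-8-en-6β-ol
Product: 25 4,4,8,10β-tetramethyl-9-vinyl-octal-8-en-6β-yl acetate (5α-H)
Conditions: Ac2O, DMAP, pyridine, 40 °C
Reagents that add atoms: acetic anhydride, CC(=O)OC(C)=O
Why: DMAP-catalysed acylation of the hindered axial alcohol installs the acetate with retention at C6.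

Step 16
Reactants: 25 4,4,8,10β-tetramethyl-9-vinyl-octal-8-en-6β-yl acetate; 26 4-bromofuran-2(5H)-one
Product: 28 6β-acetoxylabda-8,13-dien-15,16-olide, (5S,6R,10S) (target), via alkylborane 27 (not isolated)
Conditions: 9-BBN, THF, rt; then 26, PdCl2(dppf) (5 mol%), AsPh3, aqueous K3PO4, DMF, rt
Reagents that add atoms: none
Why: B-alkyl Suzuki–Miyaura coupling: 9-BBN adds anti-Markovnikov to the vinyl group only (the tetrasubstituted 8,9-alkene is inert, the acetate is tolerated) and the alkylborane couples at C4 of the β-bromobutenolide, which forms C12–C13 and completes the target.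

**Compound list**

1 | 4-methylpent-3-en-2-one (mesityl oxide) | CC(=O)C=C(C)C | starting material
2 | allyltrimethylsilane | C=CC[Si](C)(C)C | starting material
3 | 4,4-dimethylhept-6-en-2-one | CC(=O)CC(C)(C)CC=C | intermediate
4 | acetaldehyde | CC=O | starting material
5 | lithium 4,4-dimethylhepta-1,6-dien-2-olate | [Li]OC(=C)CC(C)(C)CC=C | intermediate (not isolated)
6 | 2-hydroxy-6,6-dimethylnon-8-en-4-one (racemic) | CC(O)CC(=O)CC(C)(C)CC=C | intermediate
7 | 6,6-dimethyl-4-oxonon-8-en-2-yl methanesulfonate | CC(OS(C)(=O)=O)CC(=O)CC(C)(C)CC=C | intermediate (not isolated)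
8 | (E)-6,6-dimethylnona-2,8-dien-4-one | C/C=C/C(=O)CC(C)(C)CC=C | intermediate
9 | tert-butyl{[(2E,4Z)-6,6-dimethylnona-2,4,8-trien-4-yl]oxy}dimethylsilane | C/C=C/C(O[Si](C)(C)C(C)(C)C)=C/C(C)(C)CC=C | intermediate
10 | (E)-3-iodobut-2-enoic acid | C/C(I)=C\C(=O)O | starting material
11 | (S)-4-benzyloxazolidin-2-one | O=C1N[C@@H](Cc2ccccc2)CO1 | starting material
12 | (E)-3-iodobut-2-enoic pivalic anhydride | C/C(I)=C\C(=O)OC(=O)C(C)(C)C | intermediate (not isolated)
13 | (S)-4-benzyl-3-[(E)-3-iodobut-2-enoyl]oxazolidin-2-one | C/C(I)=C\C(=O)N1[C@@H](Cc2ccccc2)COC1=O | intermediate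
14 | 9-[(5Z,7E)-6-(tert-butyldimethylsilyloxy)-4,4-dimethylnona-5,7-dien-1-yl]-9-borabicyclo[3.3.1]nonane | C/C=C/C(O[Si](C)(C)C(C)(C)C)=C/C(C)(C)CCCB1C2CCCC1CCC2 | intermediate (not isolated)
15 | (S)-4-benzyl-3-[(2E,8Z,10E)-9-(tert-butyldimethylsilyloxy)-3,7,7-trimethyldodeca-2,8,10-trienoyl]oxazolidin-2-one | O=C(/C=C(\C)CCCC(C)(C)/C=C(O[Si](C)(C)C(C)(C)C)/C=C/C)N1[C@@H](Cc2ccccc2)COC1=O | intermediate
16 | (S)-4-benzyl-3-acyloxazolidin-2-one of 6-(tert-butyldimethylsilyloxy)-4,4,8β,10β-tetramethyl-trans-octal-6-ene-9β-carboxylic acid (5α-H) | CC(C)(C)[Si](C)(C)OC1=C[C@H](C)[C@H](C(=O)N3[C@@H](Cc4ccccc4)COC3=O)[C@@]2(C)CCCC(C)(C)[C@H]12 | intermediate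
17 | S-ethyl 6-(tert-butyldimethylsilyloxy)-4,4,8β,10β-tetramethyl-trans-octal-6-ene-9β-carbothioate (5α-H) | CC(C)(C)[Si](C)(C)OC1=C[C@H](C)[C@H](C(=O)SCC)[C@@]2(C)CCCC(C)(C)[C@H]12 | intermediate
18 | S-ethyl 4,4,8,10β-tetramethyl-6-oxo-octal-7-ene-9β-carbothioate (5α-H) | O=C1C=C(C)[C@H](C(=O)SCC)[C@@]2(C)CCCC(C)(C)[C@H]12 | intermediate
19 | S-ethyl 6-(tert-butyldimethylsilyloxy)-4,4,8,10β-tetramethyl-octala-6,8-diene-9-carbothioate (5α-H) | CC(C)(C)[Si](C)(C)OC1=CC(C)=C(C(=O)SCC)[C@@]2(C)CCCC(C)(C)[C@H]12 | intermediate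
20 | [6-(tert-butyldimethylsilyloxy)-4,4,8,10β-tetramethyl-octala-6,8-dien-9-yl]methanol (5α-H) | CC(C)(C)[Si](C)(C)OC1=CC(C)=C(CO)[C@@]2(C)CCCC(C)(C)[C@H]12 | intermediate
21 | 9-(hydroxymethyl)-4,4,8,10β-tetramethyl-octal-8-en-6-one (5α-H) | O=C1CC(C)=C(CO)[C@@]2(C)CCCC(C)(C)[C@H]12 | intermediate (not isolated)
22 | 9-(hydroxymethyl)-4,4,8,10β-tetramethyl-octal-8-en-6β-ol (5α-H) | O[C@@H]1CC(C)=C(CO)[C@@]2(C)CCCC(C)(C)[C@H]12 | intermediate
23 | 6β-hydroxy-4,4,8,10β-tetramethyl-octal-8-ene-9-carbaldehyde (5α-H) | O[C@@H]1CC(C)=C(C=O)[C@@]2(C)CCCC(C)(C)[C@H]12 | intermediate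
24 | 4,4,8,10β-tetramethyl-9-vinyl-octal-8-en-6β-ol (5α-H) | O[C@@H]1CC(C)=C(C=C)[C@@]2(C)CCCC(C)(C)[C@H]12 | intermediate
25 | 4,4,8,10β-tetramethyl-9-vinyl-octal-8-en-6β-yl acetate (5α-H) | CC(=O)O[C@@H]1CC(C)=C(C=C)[C@@]2(C)CCCC(C)(C)[C@H]12 | intermediate
26 | 4-bromofuran-2(5H)-one | O=C1C=C(Br)CO1 | starting material
27 | 9-[2-(6β-acetoxy-4,4,8,10β-tetramethyl-octal-8-en-9-yl)ethyl]-9-borabicyclo[3.3.1]nonane (5α-H) | CC(=O)O[C@@H]1CC(C)=C(CCB3C4CCCC3CCC4)[C@@]2(C)CCCC(C)(C)[C@H]12 | intermediate (not isolated)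
28 | 6β-acetoxylabda-8,13-dien-15,16-olide, (5S,6R,10S); 4-[2-(6β-acetoxy-4,4,8,10β-tetramethyl-octal-8-en-9-yl)ethyl]furan-2(5H)-one | CC(=O)O[C@@H]1CC(C)=C(CCC2=CC(=O)OC2)[C@@]2(C)CCCC(C)(C)[C@H]12 | target

**Step count and risks**

Total: 16 steps. Longest linear sequence: 15 steps (steps 1–4 and 6–16); step 5 is a one-step side branch.

Steps most likely to fail:

1. Step 7. The hindered β,β-disubstituted acceptor may react only as far as the first C–C bond: the silyl group is lost from the zwitterion before C9 closes onto C8, so that ring A forms without ring B. Fallback (stepwise ionic double Michael sequence in place of the concerted cycloaddition), from 15: TiCl4 in CH2Cl2 at −78 °C should drive the Mukaiyama–Michael addition and, after aqueous work-up, give the monocyclic keto imide (S)-4-benzyl-3-{2-[2-((E)-but-2-enoyl)-1,3,3-trimethylcyclohexyl]acetyl}oxazolidin-2-one F1. NaN(SiMe3)2 in THF at −78 °C then closes ring B by intramolecular Michael addition of the imide enolate (C9) to the enone (C8), which should give the 6-oxo-4,4,8α,10β-tetramethyl-trans-decalin-9β-carbonyl oxazolidinone F2 with the 8-methyl group equatorial. TBSOTf/Et3N converts it into the silyl enol ether F3 (the C8 epimer of 16), LiSEt into the thioester F4 (the C8 epimer of 17), and Pd(OAc)2 oxidation of F4 rejoins the route at 18, where C8 is trigonal.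

2. Step 8. The thiolate may attack the ring carbonyl of the oxazolidinone, or fail to reach the congested exocyclic carbonyl. Fallback (reductive removal of the auxiliary, with an aldehyde instead of a thioester as the group that directs the double-bond shift), from 16: LiBH4 with one equivalent of H2O in Et2O at 0 °C should give the primary alcohol [6-(tert-butyldimethylsilyloxy)-4,4,8β,10β-tetramethyl-trans-octal-6-en-9β-yl]methanol F5. Buffered DMP (triacetoxyperiodinane) gives the 9β-carbaldehyde F6, Pd(OAc)2 the 6-oxo-7-ene-9β-carbaldehyde F7, and TBSOTf/Et3N the 6-silyloxy-6,8-diene-9-carbaldehyde F8. NaBH4 reduces F8 to 20.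

3. Step 12. The 8,9-double bond may migrate into conjugation (7,8) at the β,γ-unsaturated ketone stage, or the allylic alcohol of the dienol ether may ionise during desilylation. Fallback (the 6-hydroxyl is set before the double bond, which is then made by selenoxide elimination), from 17: Bu4NF/AcOH followed by NaBH4 should give, through the saturated 6-ketone S-ethyl 4,4,8β,10β-tetramethyl-6-oxo-trans-decalin-9β-carbothioate F9, the S-ethyl 6β-hydroxy-4,4,8β,10β-tetramethyl-trans-decalin-9β-carbothioate F10. LiN(i-Pr)2 (2.3 equiv) and PhSeBr give the 9α-phenylselanyl thioester F11; H2O2/pyridine oxidises it and syn-elimination with H-8α gives S-ethyl 6β-hydroxy-4,4,8,10β-tetramethyl-octal-8-ene-9-carbothioate F12. i-Bu2AlH reduces F12 to 22.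

**Further compounds**

F1 | step 7 | (S)-4-benzyl-3-{2-[2-((E)-but-2-enoyl)-1,3,3-trimethylcyclohexyl]acetyl}oxazolidin-2-one (ring A only; C10 as in 16, H-5 anti to the C10 methyl) | C/C=C/C(=O)[C@H]1C(C)(C)CCC[C@]1(C)CC(=O)N1[C@@H](Cc2ccccc2)COC1=O
F2 | step 7 | (S)-4-benzyl-3-acyloxazolidin-2-one of 4,4,8α,10β-tetramethyl-6-oxo-trans-decalin-9β-carboxylic acid (5α-H) | O=C1C[C@@H](C)[C@H](C(=O)N3[C@@H](Cc4ccccc4)COC3=O)[C@@]2(C)CCCC(C)(C)[C@H]12
F3 | step 7 | (S)-4-benzyl-3-acyloxazolidin-2-one of 6-(tert-butyldimethylsilyloxy)-4,4,8α,10β-tetramethyl-trans-octal-6-ene-9β-carboxylic acid (C8 epimer of 16) | CC(C)(C)[Si](C)(C)OC1=C[C@@H](C)[C@H](C(=O)N3[C@@H](Cc4ccccc4)COC3=O)[C@@]2(C)CCCC(C)(C)[C@H]12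
F4 | step 7 | S-ethyl 6-(tert-butyldimethylsilyloxy)-4,4,8α,10β-tetramethyl-trans-octal-6-ene-9β-carbothioate (C8 epimer of 17) | CC(C)(C)[Si](C)(C)OC1=C[C@@H](C)[C@H](C(=O)SCC)[C@@]2(C)CCCC(C)(C)[C@H]12
F5 | step 8 | [6-(tert-butyldimethylsilyloxy)-4,4,8β,10β-tetramethyl-trans-octal-6-en-9β-yl]methanol (5α-H) | CC(C)(C)[Si](C)(C)OC1=C[C@H](C)[C@H](CO)[C@@]2(C)CCCC(C)(C)[C@H]12
F6 | step 8 | 6-(tert-butyldimethylsilyloxy)-4,4,8β,10β-tetramethyl-trans-octal-6-ene-9β-carbaldehyde (5α-H) | CC(C)(C)[Si](C)(C)OC1=C[C@H](C)[C@H](C=O)[C@@]2(C)CCCC(C)(C)[C@H]12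
F7 | step 8 | 4,4,8,10β-tetramethyl-6-oxo-octal-7-ene-9β-carbaldehyde (5α-H) | O=C1C=C(C)[C@H](C=O)[C@@]2(C)CCCC(C)(C)[C@H]12
F8 | step 8 | 6-(tert-butyldimethylsilyloxy)-4,4,8,10β-tetramethyl-octala-6,8-diene-9-carbaldehyde (5α-H) | CC(C)(C)[Si](C)(C)OC1=CC(C)=C(C=O)[C@@]2(C)CCCC(C)(C)[C@H]12
F9 | step 12 | S-ethyl 4,4,8β,10β-tetramethyl-6-oxo-trans-decalin-9β-carbothioate (5α-H) | O=C1C[C@H](C)[C@H](C(=O)SCC)[C@@]2(C)CCCC(C)(C)[C@H]12
F10 | step 12 | S-ethyl 6β-hydroxy-4,4,8β,10β-tetramethyl-trans-decalin-9β-carbothioate (5α-H) | O[C@@H]1C[C@H](C)[C@H](C(=O)SCC)[C@@]2(C)CCCC(C)(C)[C@H]12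
F11 | step 12 | S-ethyl 6β-hydroxy-4,4,8β,10β-tetramethyl-9α-(phenylselanyl)-trans-decalin-9β-carbothioate (5α-H) | O[C@@H]1C[C@H](C)[C@]([Se]c3ccccc3)(C(=O)SCC)[C@@]2(C)CCCC(C)(C)[C@H]12
F12 | step 12 | S-ethyl 6β-hydroxy-4,4,8,10β-tetramethyl-octal-8-ene-9-carbothioate (5α-H) | O[C@@H]1CC(C)=C(C(=O)SCC)[C@@]2(C)CCCC(C)(C)[C@H]12
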